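The plan cuts the O1–C8a aryl ether bond of ring C. In the target, C3 carries one hydrogen next to C2H2–O1. Exchanging that hydrogen for a second CH2OH makes C3 the prochiral carbon of a 2-aryl-2-benzylpropane-1,3-diol whose ring A carbon C8a bears bromine. A chiral palladium catalyst then couples C8a with one of the two enantiotopic hydroxymethyl oxygens. This single operation forms O1–C8a, closes ring C and fixes a quaternary C3 that cannot epimerise. The spare CH2OH is later oxidised and expelled as CO with retention. Ring B travels as its 2',5'-dimethoxy-4'-MOM ether, so cerium(IV) and mild acid release the hydroxyquinone, never base.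

Key step: step 12

Conventions: prenyl = 3-methylbut-2-en-1-yl. Isoflavan numbering is used (ring A C4a–C8a, ring C O1–C4, ring B primed).

Assumption 1: the sense of induction of the spiro ligand on this substrate cannot be predicted safely. SDP(O) is used as the enantiomer that delivers the R alcohol in a pilot run.

Assumption 2: 2,5-dimethoxyphenol is taken as purchasable.

Design remark: O4' carries MOM instead of methyl. A prenylated quinone with a C3–H next to it could tautomerise to a quinone methide in base, which would racemise C3 or form a chromenol.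

Stereochemical bookkeeping: the descriptors run R (23), S (24), R (25–27). The letter changes come from CIP ranking only; the spatial arrangement at C3 stays the same throughout.

Step 1
Reactants: 1 1,3-dimethoxybenzene; 2 prenyl bromide
Product: 4 1,3-dimethoxy-2-prenylbenzene, via 2,6-dimethoxyphenyllithium 3 (not isolated)
Conditions: n-BuLi, THF, 0 °C to rt; then 2, 0 °C to rt
Reagents that add atoms: prenyl bromide (2), CC(C)=CCBr
Why: Directed ortho-metalation places lithium between the two methoxy groups, and the aryllithium displaces the primary allylic bromide in an SN2 alkylation.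

Step 2
Reactants: 4 1,3-dimethoxy-2-prenylbenzene
Product: 6 2,4-dimethoxy-3-prenylbenzaldehyde, via aryl iminium salt 5 (not isolated)
Conditions: POCl3, DMF, 0 to 50 °C; then ice-cold aq NaOAc
Reagents that add atoms: N,N-dimethylformamide, CN(C)C=O; water, O
Why: Vilsmeier–Haack formylation enters one of the two equivalent positions ortho to one methoxy group and para to the other, and the weak chloroiminium electrophile and buffered quench should leave the trisubstituted alkene alone.

Step 3
Reactants: 6 2,4-dimethoxy-3-prenylbenzaldehyde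
Product: 10 6-bromo-2,4-dimethoxy-3-prenylbenzaldehyde, via lithium amino alkoxide 7 (not isolated), via ortho-lithiated amino alkoxide 8 (not isolated), via brominated amino alkoxide 9 (not isolated)
Conditions: MeNHCH2CH2NMe2, n-BuLi, THF, −20 °C; 6; n-BuLi, −20 °C; BrCl2CCCl2Br, −78 °C; then H2O
Reagents that add atoms: 1,2-dibromo-1,1,2,2-tetrachloroethane, ClC(Cl)(Br)C(Cl)(Cl)Br
Why: In situ protection of the aldehyde as a chelating α-amino alkoxide directs ortho-lithiation to C6 (C2 is blocked), a positive-bromine donor traps the carbanion, and water returns the aldehyde.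

Step 4
Reactants: 10 6-bromo-2,4-dimethoxy-3-prenylbenzaldehyde
Product: 11 (6-bromo-2,4-dimethoxy-3-prenylphenyl)methanol
Conditions: NaBH4, MeOH/THF, 0 °C
Reagents that add atoms: none
Why: Borohydride reduction of an aromatic aldehyde leaves the aryl bromide and the isolated alkene untouched.

Step 5
Reactants: 11 (6-bromo-2,4-dimethoxy-3-prenylphenyl)methanol
Product: 12 1-bromo-2-(bromomethyl)-3,5-dimethoxy-4-prenylbenzene
Conditions: CBr4, PPh3, CH2Cl2, 0 °C; short filtration, used at once
Reagents that add atoms: carbon tetrabromide, BrC(Br)(Br)Br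
Why: The Appel reaction converts the activated benzylic alcohol to the bromide under neutral conditions, so no HBr is present to add to the prenyl group.

Step 6
Reactants: 13 2,5-dimethoxyphenol
Product: 14 2,4-dibromo-3,6-dimethoxyphenol
Conditions: NBS (2 equiv), MeCN, 0 °C, dark
Reagents that add atoms: N-bromosuccinimide, O=C1CCC(=O)N1Br
Why: In this electrophilic aromatic substitution the free hydroxyl sends bromine to its open para and ortho positions, both also ortho to a methoxy group, and the remaining C–H is far less activated.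

Step 7
Reactants: 14 2,4-dibromo-3,6-dimethoxyphenol
Product: 15 1,3-dibromo-2,5-dimethoxy-4-(methoxymethoxy)benzene
Conditions: MOMCl, i-Pr2NEt, CH2Cl2, 0 °C to rt
Reagents that add atoms: chloromethyl methyl ether, COCCl
Why: O-alkylation of the acidic phenol installs an acetal that withstands base, hydride, palladium and heat but remains removable by acid.

Step 8
Reactants: 15 1,3-dibromo-2,5-dimethoxy-4-(methoxymethoxy)benzene; 2 prenyl bromide
Product: 17 1-bromo-2,5-dimethoxy-4-(methoxymethoxy)-3-prenylbenzene, via aryllithium 16 (not isolated)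
Conditions: n-BuLi (1.0 equiv), THF, −78 °C; CuBr·SMe2 (cat.), 2, −78 to 0 °C
Reagents that add atoms: prenyl bromide (2), CC(C)=CCBr
Why: Halogen–lithium exchange settles at the bromine flanked by OMe and OMOM, where the carbanion is best stabilised and chelated and strain is relieved, the other bromine lies meta so no aryne can form, and copper-catalysed allylic substitution gives the linear prenyl arene.

Step 9
Reactants: 17 1-bromo-2,5-dimethoxy-4-(methoxymethoxy)-3-prenylbenzene; 18 diethyl malonate
Product: 19 diethyl 2-[2,5-dimethoxy-4-(methoxymethoxy)-3-prenylphenyl]malonate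
Conditions: Pd2(dba)3 (cat.), P(t-Bu)3·HBF4 (cat.), K3PO4, toluene, 80 °C
Reagents that add atoms: diethyl malonate (18), CCOC(=O)CC(=O)OCC
Why: Palladium-catalysed α-arylation of a malonate (Buchwald–Hartwig type) with a bulky electron-rich phosphine accepts electron-rich ortho-alkoxy aryl bromides, and the product rests as its enolate, which prevents a second arylation.

Step 10
Reactants: 19 diethyl arylmalonate; 12 1-bromo-2-(bromomethyl)-3,5-dimethoxy-4-prenylbenzene
Product: 21 diethyl 2-[(6-bromo-2,4-dimethoxy-3-prenylphenyl)methyl]-2-[2,5-dimethoxy-4-(methoxymethoxy)-3-prenylphenyl]malonate, via sodium malonate enolate 20 (not isolated)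
Conditions: NaH, THF/DMF, 0 °C; then 12, 0 °C to rt
Reagents that add atoms: none
Why: Malonic ester alkylation (SN2) at a very reactive benzylic bromide builds the fully substituted carbon, and the aryl C–Br bond is inert to the enolate.

Step 11
Reactants: 21 dialkylated malonate
Product: 22 2-[(6-bromo-2,4-dimethoxy-3-prenylphenyl)methyl]-2-[2,5-dimethoxy-4-(methoxymethoxy)-3-prenylphenyl]propane-1,3-diol (achiral, prochiral at C2 of the propane chain, the future C3)
Conditions: LiAlH4, THF, 0 °C to rt; aqueous work-up
Reagents that add atoms: none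
Why: Hydride reduction of both esters of a malonate without α-hydrogen cannot be diverted by enolisation, and at or below room temperature the aryl bromide, acetal and alkenes should survive.

Step 12
Reactants: 22 prochiral bromo diol
Product: 23 [(3R)-3-[2,5-dimethoxy-4-(methoxymethoxy)-3-prenylphenyl]-5,7-dimethoxy-6-prenyl-3,4-dihydro-2H-chromen-3-yl]methanol
Conditions: Pd(OAc)2 (5 mol %), SDP(O) [7-diphenylphosphino-7'-diphenylphosphoryl-1,1'-spirobiindane] (7.5 mol %; the antipode that gives 3R), Cs2CO3, degassed toluene, 60–80 °C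
Reagents that add atoms: none
Why: Pd(0) formed in situ adds oxidatively to the only C(sp2)–Br bond (C8a), carbonate-assisted exchange of bromide for one hydroxymethyl oxygen gives a seven-membered aryl-palladium alkoxide (Pd, C8a, C4a, C4, C3, C2, O), and C–O reductive elimination releases the chroman and Pd(0). The closest known reaction type is the Buchwald–Hartwig-type intramolecular etherification in its desymmetrising form on 2-substituted 2-(2-halobenzyl)propane-1,3-diols. Ring C closes as a six-membered ring by this reductive elimination, which joins O1 to C8a with C4, C3 and C2 as the tether inside the new ring. C3 becomes stereogenic without any bond to it being made or broken, and the chiral P,O-ligand decides which enantiotopic alkoxide arm sits on palladium in the product-forming palladacycle. The selectivity needed is enantiotopic-group selection, and the substrate supports it through the large size difference at C3 between the ortho-methoxylated ring B, expected pseudo-equatorial in a chair-like palladacycle, and the small free CH2OH. Further reaction is excluded because no second halide remains, the trisubstituted prenyl alkenes are out of reach and poor Heck partners, and methyl ethers and the acetal are inert to carbonate.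

Step 13
Reactants: 23 (R)-chroman-3-ylmethanol
Product: 24 (3S)-3-[2,5-dimethoxy-4-(methoxymethoxy)-3-prenylphenyl]-5,7-dimethoxy-6-prenyl-3,4-dihydro-2H-chromene-3-carbaldehyde
Conditions: Dess–Martin periodinane, CH2Cl2, 0 °C to rt
Reagents that add atoms: none
Why: Dess–Martin oxidation handles hindered neopentyl-type primary alcohols under nearly neutral conditions, spares alkenes, ethers and the acetal, and gives an aldehyde without α-hydrogen, so C3 cannot epimerise.

Step 14
Reactants: 24 (S)-aldehyde
Product: 25 (3R)-3-[2,5-dimethoxy-4-(methoxymethoxy)-3-prenylphenyl]-5,7-dimethoxy-6-prenyl-3,4-dihydro-2H-chromene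
Conditions: RhCl(PPh3)3 (1.1 equiv), degassed xylene, 130 °C
Reagents that add atoms: none
Why: In the Tsuji–Wilkinson decarbonylation Rh(I) adds to the formyl C–H bond, C3 migrates from the acyl carbon to rhodium with extrusion of CO, and C3–H reductive elimination follows on the same face, so hydrogen takes the place of the formyl group with retention.

Step 15
Reactants: 25 (3R)-isoflavan
Product: 26 5-[(3R)-5,7-dimethoxy-6-prenylchroman-3-yl]-2-(methoxymethoxy)-3-prenylcyclohexa-2,5-diene-1,4-dione
Conditions: (NH4)2Ce(NO3)6 (2.2 equiv), MeCN/H2O, 0 °C, short contact time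
Reagents that add atoms: water, O
Why: Cerium(IV) oxidative demethylation picks ring B, the only ring with para-disposed methoxy groups (C2', C5') and the lower oxidation potential, it is the standard last step for prenylated quinones, and the MOM group keeps O4' masked while oxidant is present.

Step 16
Reactants: 26 MOM-protected quinone
Product: 27 5-[(3R)-5,7-dimethoxy-6-prenylchroman-3-yl]-2-hydroxy-3-prenylcyclohexa-2,5-diene-1,4-dione (target)
Conditions: 1 M aq HCl (cat.), THF, rt
Reagents that add atoms: none
Why: In this acid-catalysed acetal hydrolysis the MOM group sits on a vinylogous carboxylate oxygen and loses an excellent leaving group, so dilute acid suffices, too weak to cyclise the prenyl groups and free of the base that could scramble C3.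

Compound list
1 | 1,3-dimethoxybenzene | COc1cccc(OC)c1 | starting material
2 | prenyl bromide (1-bromo-3-methylbut-2-ene) | CC(C)=CCBr | starting material
3 | 2,6-dimethoxyphenyllithium | COc1cccc(OC)c1[Li] | intermediate
4 | 1,3-dimethoxy-2-prenylbenzene | COc1cccc(OC)c1CC=C(C)C | intermediate
5 | (2,4-dimethoxy-3-prenylbenzylidene)dimethyliminium dichlorophosphate | COc1ccc(C=[N+](C)C)c(OC)c1CC=C(C)C.[O-]P(=O)(Cl)Cl | intermediate
6 | 2,4-dimethoxy-3-prenylbenzaldehyde | COc1ccc(C=O)c(OC)c1CC=C(C)C | intermediate
7 | lithium α-amino alkoxide of 6 | COc1ccc(C([O-])N(C)CCN(C)C)c(OC)c1CC=C(C)C.[Li+] | intermediate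
8 | C6-lithiated α-amino alkoxide | COc1cc([Li])c(C([O-])N(C)CCN(C)C)c(OC)c1CC=C(C)C.[Li+] | intermediate
9 | C6-brominated α-amino alkoxide | COc1cc(Br)c(C([O-])N(C)CCN(C)C)c(OC)c1CC=C(C)C.[Li+] | intermediate
10 | 6-bromo-2,4-dimethoxy-3-prenylbenzaldehyde | COc1cc(Br)c(C=O)c(OC)c1CC=C(C)C | intermediate
11 | (6-bromo-2,4-dimethoxy-3-prenylphenyl)methanol | COc1cc(Br)c(CO)c(OC)c1CC=C(C)C | intermediate
12 | 1-bromo-2-(bromomethyl)-3,5-dimethoxy-4-prenylbenzene | COc1cc(Br)c(CBr)c(OC)c1CC=C(C)C | intermediate
13 | 2,5-dimethoxyphenol | COc1ccc(OC)c(O)c1 | starting material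
14 | 2,4-dibromo-3,6-dimethoxyphenol | COc1cc(Br)c(OC)c(Br)c1O | intermediate
15 | 1,3-dibromo-2,5-dimethoxy-4-(methoxymethoxy)benzene | COCOc1c(OC)cc(Br)c(OC)c1Br | intermediate
16 | 3-bromo-2,5-dimethoxy-6-(methoxymethoxy)phenyllithium | COCOc1c(OC)cc(Br)c(OC)c1[Li] | intermediate
17 | 1-bromo-2,5-dimethoxy-4-(methoxymethoxy)-3-prenylbenzene | COCOc1c(OC)cc(Br)c(OC)c1CC=C(C)C | intermediate
18 | diethyl malonate | CCOC(=O)CC(=O)OCC | starting material
19 | diethyl 2-[2,5-dimethoxy-4-(methoxymethoxy)-3-prenylphenyl]malonate | CCOC(=O)C(C(=O)OCC)c1cc(OC)c(OCOC)c(CC=C(C)C)c1OC | intermediate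
20 | sodium enolate of 19 | CCOC(=O)C(=C([O-])OCC)c1cc(OC)c(OCOC)c(CC=C(C)C)c1OC.[Na+] | intermediate
21 | diethyl 2-[(6-bromo-2,4-dimethoxy-3-prenylphenyl)methyl]-2-[2,5-dimethoxy-4-(methoxymethoxy)-3-prenylphenyl]malonate | CCOC(=O)C(Cc1c(Br)cc(OC)c(CC=C(C)C)c1OC)(C(=O)OCC)c1cc(OC)c(OCOC)c(CC=C(C)C)c1OC | intermediate
22 | 2-[(6-bromo-2,4-dimethoxy-3-prenylphenyl)methyl]-2-[2,5-dimethoxy-4-(methoxymethoxy)-3-prenylphenyl]propane-1,3-diol | COc1cc(Br)c(CC(CO)(CO)c2cc(OC)c(OCOC)c(CC=C(C)C)c2OC)c(OC)c1CC=C(C)C | intermediate
23 | [(3R)-3-[2,5-dimethoxy-4-(methoxymethoxy)-3-prenylphenyl]-5,7-dimethoxy-6-prenylchroman-3-yl]methanol | COc1cc2c(c(OC)c1CC=C(C)C)C[C@](CO)(c1cc(OC)c(OCOC)c(CC=C(C)C)c1OC)CO2 | intermediate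
24 | (3S)-3-[2,5-dimethoxy-4-(methoxymethoxy)-3-prenylphenyl]-5,7-dimethoxy-6-prenylchroman-3-carbaldehyde | COc1cc2c(c(OC)c1CC=C(C)C)C[C@](C=O)(c1cc(OC)c(OCOC)c(CC=C(C)C)c1OC)CO2 | intermediate
25 | (3R)-3-[2,5-dimethoxy-4-(methoxymethoxy)-3-prenylphenyl]-5,7-dimethoxy-6-prenylchroman | COc1cc2c(c(OC)c1CC=C(C)C)C[C@H](c1cc(OC)c(OCOC)c(CC=C(C)C)c1OC)CO2 | intermediate
26 | 5-[(3R)-5,7-dimethoxy-6-prenylchroman-3-yl]-2-(methoxymethoxy)-3-prenylcyclohexa-2,5-diene-1,4-dione | COc1cc2c(c(OC)c1CC=C(C)C)C[C@H](C1=CC(=O)C(OCOC)=C(CC=C(C)C)C1=O)CO2 | intermediate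
27 | 5-[(3R)-5,7-dimethoxy-6-prenylchroman-3-yl]-2-hydroxy-3-prenylcyclohexa-2,5-diene-1,4-dione (CNP0241224.1) | COc1cc2c(c(OC)c1CC=C(C)C)C[C@H](C1=CC(=O)C(O)=C(CC=C(C)C)C1=O)CO2 | target

Total step count: 16. Longest linear sequence: 12 steps (steps 1–5, then 10–16). The ring B branch (steps 6–9) joins at step 10.

Steps most likely to fail

1. Step 12.
- What may go wrong: discrimination between the two hydroxymethyl arms may be weak because the bulky ring B crowds the ligand pocket. Alkoxide binding at the neopentyl position may be slow, letting β-hydride elimination and loss of bromine take over.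
- Fallback (from 22, back at 23): stereocontrol passes to an enzyme, and the metal-catalysed closure runs without a chiral ligand. Lipase-catalysed monoacetylation of 22 (vinyl acetate, immobilised lipase chosen by screening, MTBE) should give the (R)-monoacetate F1. Silylation of the free arm (TBDPSCl, imidazole, DMF) gives the silyl ether acetate F2. Methanolysis (K2CO3, MeOH, 0 °C) frees the other arm as the mono-TBDPS diol F3. Ring closure with Pd(OAc)2, racemic 2-(di-tert-butylphosphino)-1,1'-binaphthyl and Cs2CO3 in toluene gives the silylated chroman F4, and TBAF in THF returns 23. The protecting-group swap keeps a monoacetate away from base, where 1,3-acyl migration would racemise it.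

2. Step 14.
- What may go wrong: rhodium insertion and CO extrusion may be sluggish at the congested formyl group. β-Hydride elimination from the tertiary alkyl-rhodium hydride could lead towards an isoflavene. Configuration at the benzylic centre could be partly lost, and rhodium hydride could shift the prenyl double bonds.
- Fallback (from 19 and 12, back at 25): the tertiary centre is made directly by auxiliary control, so no carbon has to be removed. Saponification and decarboxylation of 19 (KOH, aq EtOH; then pH 4, 60 °C) gives the arylacetic acid F5. Activation with pivaloyl chloride and coupling with lithiated (R)-4-benzyloxazolidin-2-one gives the imide F6. Evans alkylation (NaHMDS, THF, −78 °C, then 12) attacks the chelated Z-enolate on the face away from the benzyl group and should give the (2R)-alkylated imide F7. LiBH4 in wet ether releases the (R)-primary alcohol F8. The same achiral palladium-catalysed O-arylation as above closes ring C to 25.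

3. Step 3.
- What may go wrong: deprotonation could compete at the benzylic and allylic CH2 of the prenyl group. Metalation could occur next to the 4-methoxy group instead of next to the amino alkoxide. Lithiation could be incomplete.
- Fallback (from 4, back at 10): bromine is placed by steric control before the formyl group, so no organolithium base meets the prenyl group. Iridium-catalysed C–H borylation of 4 ([Ir(OMe)(cod)]2, dtbpy, B2pin2, THF, 70 °C) goes to the only ring C–H without an ortho substituent and should give the pinacol boronate F9. Copper(II) bromide in aqueous methanol converts it into 5-bromo-1,3-dimethoxy-2-prenylbenzene F10. Vilsmeier–Haack formylation then enters one of the two equivalent positions ortho to bromine and para to a methoxy group and gives 10.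

Further compounds
F1 | step 12 | (R)-monoacetate of diol 22 | COc1cc(Br)c(C[C@](CO)(c2cc(OC)c(OCOC)c(CC=C(C)C)c2OC)COC(C)=O)c(OC)c1CC=C(C)C
F2 | step 12 | (S)-acetate TBDPS ether of diol 22 | COc1cc(Br)c(C[C@](CO[Si](c2ccccc2)(c2ccccc2)C(C)(C)C)(c2cc(OC)c(OCOC)c(CC=C(C)C)c2OC)COC(C)=O)c(OC)c1CC=C(C)C
F3 | step 12 | (S)-mono-TBDPS ether of diol 22 | COc1cc(Br)c(C[C@](CO[Si](c2ccccc2)(c2ccccc2)C(C)(C)C)(c2cc(OC)c(OCOC)c(CC=C(C)C)c2OC)CO)c(OC)c1CC=C(C)C
F4 | step 12 | (S)-TBDPS ether of chromanylmethanol 23 | COc1cc2c(c(OC)c1CC=C(C)C)C[C@](CO[Si](c1ccccc1)(c1ccccc1)C(C)(C)C)(c1cc(OC)c(OCOC)c(CC=C(C)C)c1OC)CO2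
F5 | step 14 | 2-[2,5-dimethoxy-4-(methoxymethoxy)-3-prenylphenyl]acetic acid | OC(=O)Cc1cc(OC)c(OCOC)c(CC=C(C)C)c1OC
F6 | step 14 | (4R)-4-benzyl-3-(arylacetyl)oxazolidin-2-one | O=C1OC[C@@H](Cc2ccccc2)N1C(=O)Cc1cc(OC)c(OCOC)c(CC=C(C)C)c1OC
F7 | step 14 | (4R)-4-benzyl-3-[(2R)-2-aryl-3-(6-bromo-2,4-dimethoxy-3-prenylphenyl)propanoyl]oxazolidin-2-one | O=C1OC[C@@H](Cc2ccccc2)N1C(=O)[C@H](Cc1c(Br)cc(OC)c(CC=C(C)C)c1OC)c1cc(OC)c(OCOC)c(CC=C(C)C)c1OC
F8 | step 14 | (2R)-2-aryl-3-(6-bromo-2,4-dimethoxy-3-prenylphenyl)propan-1-ol | OC[C@H](Cc1c(Br)cc(OC)c(CC=C(C)C)c1OC)c1cc(OC)c(OCOC)c(CC=C(C)C)c1OC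
F9 | step 3 | 2-(3,5-dimethoxy-4-prenylphenyl)-4,4,5,5-tetramethyl-1,3,2-dioxaborolane | COc1cc(B2OC(C)(C)C(C)(C)O2)cc(OC)c1CC=C(C)C
F10 | step 3 | 5-bromo-1,3-dimethoxy-2-prenylbenzene | COc1cc(Br)cc(OC)c1CC=C(C)C
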